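**Assumption:** the target has no stereocentre (it is achiral), so "single enantiomer" does not apply. The only stereo-element in the route is the Z alkene of intermediate 10, which is fixed by the coumarin ring it comes from.

## Retrosynthetic overview

1. The pyran ring is closed last: the O1–C2 bond comes from intramolecular Mitsunobu etherification of a (Z)-2-aryl-3-(2-hydroxyaryl)allyl alcohol.
2. That allyl alcohol comes from hydride reduction of a 3-arylcoumarin (glycycoumarin triacetate), which carries the full carbon skeleton.
3. The coumarin (C3=C4 bond and lactone) comes from Perkin condensation of an A-ring salicylaldehyde with 2,4-dihydroxyphenylacetic acid.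
4. The A-ring pattern is set from phloroglucinol: the one free OH of the bis-MOM ether directs ortho-prenylation, then formylation at its only remaining ortho site, and is then methylated to become the 5-OMe.
5. Ring order: rings A and B are bought as arenes; the pyranone ring is formed in step 6 and converted to the 2H-pyran in steps 7–8.

## Route

**Step 1**
Reactants: 1, phloroglucinol
Product: 2, 3,5-bis(methoxymethoxy)phenol
Conditions: MOMCl (2.0 eq), i-Pr2NEt, DMF, 0 °C → rt; chromatography (mono- and tris-ethers recycled)
Reagents that add atoms: chloromethyl methyl ether, COCCl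
Why: Statistical O-alkylation (Williamson-type) of a C3-symmetric triol, so only one bis-ether is possible; expect roughly 35–45%.

**Step 2**
Reactants: 2, 3,5-bis(methoxymethoxy)phenol; 3, prenyl bromide
Product: 4, 3,5-bis(methoxymethoxy)-2-(3-methylbut-2-en-1-yl)phenol
Conditions: NaH (1.05 eq), toluene, 0 °C; then 3 (1.0 eq), rt
Reagents that add atoms: prenyl bromide (compound 3), CC(C)=CCBr
Why: Ortho-selective C-alkylation of a sodium phenoxide ion pair in a non-polar solvent; the two ortho positions are equivalent, so one regioisomer forms.

**Step 3**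
Reactants: 4
Product: 5, 2-hydroxy-4,6-bis(methoxymethoxy)-3-(3-methylbut-2-en-1-yl)benzaldehyde
Conditions: MgCl2 (anhydrous), Et3N, (CH2O)n, MeCN, reflux
Reagents that add atoms: paraformaldehyde (formaldehyde), C=O
Why: Casnati–Skattebøl magnesium-phenoxide ortho-formylation; the only free ortho position lies between the OH and an OMOM, so the CHO is placed regiospecifically.

**Step 4**
Reactants: 5
Product: 6, 2-methoxy-4,6-bis(methoxymethoxy)-3-(3-methylbut-2-en-1-yl)benzaldehyde
Conditions: MeI, K2CO3, DMF, rt → 40 °C
Reagents that add atoms: iodomethane, CI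
Why: Williamson O-methylation of the only free (chelated) phenol fixes the future 5-OMe between the prenyl group and the formyl carbon.

**Step 5**
Reactants: 6
Product: 7, 4,6-dihydroxy-2-methoxy-3-(3-methylbut-2-en-1-yl)benzaldehyde
Conditions: 3 M aq. HCl, MeOH, rt → 40 °C (stop at full conversion)
Reagents that add atoms: none
Why: Mild acidic acetal hydrolysis removes both MOM groups; the aryl methyl ether and aldehyde are stable, and the prenyl group tolerates brief dilute acid.

**Step 6**
Reactants: 7; 8, 2,4-dihydroxyphenylacetic acid
Product: 9, glycycoumarin triacetate = 4-[7-acetoxy-5-methoxy-6-(3-methylbut-2-en-1-yl)-2-oxo-2H-chromen-3-yl]-1,3-phenylene diacetate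
Conditions: Ac2O, Et3N, 110 °C
Reagents that add atoms: 2,4-dihydroxyphenylacetic acid (compound 8), OC(=O)Cc1ccc(O)cc1O; acetic anhydride, CC(=O)OC(C)=O
Why: Perkin–Oglialoro condensation; the arylacetic (mixed) anhydride enolate condenses with the aldehyde and lactonises onto the only ortho OH, while all other phenols are acetylated in situ.

**Step 7**
Reactants: 9
Product: 10, (Z)-2-(2,4-dihydroxyphenyl)-3-[4,6-dihydroxy-2-methoxy-3-(3-methylbut-2-en-1-yl)phenyl]prop-2-en-1-ol
Conditions: DIBAL-H (10 eq), THF, −78 → 0 °C; Rochelle salt work-up; use crude, no acid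
Reagents that add atoms: none
Why: 1,2-Reduction of the lactone to the ring-opened allylic alcohol with reductive cleavage of the three aryl acetates; the Z geometry is inherited from the coumarin ring.

**Step 8**
Reactants: 10
Product: 11, dehydroglyasperin C = 4-[7-hydroxy-5-methoxy-6-(3-methylbut-2-en-1-yl)-2H-chromen-3-yl]benzene-1,3-diol
Conditions: PPh3, DIAD, THF (0.01 M), 0 °C → rt
Reagents that add atoms: none
Why: Intramolecular Mitsunobu etherification of the primary allylic alcohol by the Z-disposed A-ring ortho-phenol (formally via an o-quinone methide / oxa-6π closure that only this phenol can undergo); neutral conditions avoid acid-induced pterocarpan formation from the 2'-OH.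

## Compound list

1 | phloroglucinol (benzene-1,3,5-triol) | Oc1cc(O)cc(O)c1 | starting material
2 | 3,5-bis(methoxymethoxy)phenol | COCOc1cc(O)cc(OCOC)c1 | intermediate
3 | prenyl bromide (1-bromo-3-methylbut-2-ene) | CC(C)=CCBr | starting material
4 | 3,5-bis(methoxymethoxy)-2-(3-methylbut-2-en-1-yl)phenol | COCOc1cc(O)c(CC=C(C)C)c(OCOC)c1 | intermediate
5 | 2-hydroxy-4,6-bis(methoxymethoxy)-3-(3-methylbut-2-en-1-yl)benzaldehyde | COCOc1cc(OCOC)c(C=O)c(O)c1CC=C(C)C | intermediate
6 | 2-methoxy-4,6-bis(methoxymethoxy)-3-(3-methylbut-2-en-1-yl)benzaldehyde | COCOc1cc(OCOC)c(C=O)c(OC)c1CC=C(C)C | intermediate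
7 | 4,6-dihydroxy-2-methoxy-3-(3-methylbut-2-en-1-yl)benzaldehyde | COc1c(C=O)c(O)cc(O)c1CC=C(C)C | intermediate
8 | 2,4-dihydroxyphenylacetic acid | OC(=O)Cc1ccc(O)cc1O | starting material
9 | glycycoumarin triacetate (7-acetoxy-3-(2,4-diacetoxyphenyl)-5-methoxy-6-prenylcoumarin) | COc1c2C=C(c3ccc(OC(C)=O)cc3OC(C)=O)C(=O)Oc2cc(OC(C)=O)c1CC=C(C)C | intermediate
10 | (Z)-2-(2,4-dihydroxyphenyl)-3-[4,6-dihydroxy-2-methoxy-3-(3-methylbut-2-en-1-yl)phenyl]prop-2-en-1-ol | OC/C(c1ccc(O)cc1O)=C\c1c(O)cc(O)c(CC=C(C)C)c1OC | intermediate
11 | dehydroglyasperin C | COc1c2c(cc(O)c1CC=C(C)C)OCC(c1ccc(O)cc1O)=C2 | target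

## Summary

Total steps: 8. Longest linear sequence: 8 (from phloroglucinol; compounds 3 and 8 are purchased).

Three steps most likely to fail, each with a fallback that changes the approach:

- **Step 8** (the free 2'-OH could close instead to a 3-benzylidene-2,3-dihydrobenzofuran; the polyphenol is sensitive). Fallback: change the protecting-group strategy so only the A-ring phenol is free at cyclisation. Methanolyse 9 to glycycoumarin, per-silylate (TBSCl, imidazole), then DIBAL, Mitsunobu and a final TBAF/AcOH desilylation.
- **Step 2** (competing O-prenylation, para- or di-alkylation). Fallback: transfer the prenyl group from oxygen to carbon instead. O-alkylate 2 with 3-chloro-3-methylbut-1-yne (DBU, cat. CuCl2), semi-hydrogenate (Lindlar), and run an aromatic Claisen rearrangement of the 1,1-dimethylallyl ether (about 120 °C) to give the same phenol 4.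
- **Step 7** (sluggish or over-reduction of the phenoxide-deactivated lactone; labile pentaol). Fallback: avoid the coumarin entirely and build ring C by intramolecular Wittig. From 7 as its 4-O-TBS ether: NaBH4, then PPh3·HBr to the 2-hydroxybenzylphosphonium salt, then O-alkylation with 2-bromo-1-[2,4-bis(TBSO)phenyl]ethanone and base-induced ring closure, then TBAF.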